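A ratio runs this examination: how fast partner leaks away at the start, against how fast it turns into product.

| flask | starting material | partner | free catalyst | time |
|---|---|---|---|---|
| amber | 0.250 M | 0.275 M | 0.0130 M |  |
| green | 0.150 M | 0.175 M | 0.0130 M |  |
| blue | 0.250 M | 0.275 M | 0.0190 M |  |
| ochre | 0.380 M | 0.275 M | 0.0130 M |  |
| grey | 0.250 M | 0.275 M | 0.0130 M | 200 min |

| run | time / min | [product] / M |
|---|---|---|
| amber run | 2.0 | 0.0035 |
| amber run | 3.7 | 0.0105 |
| amber run | 7.1 | 0.0184 |
| amber run | 14 | 0.0409 |
| amber run | 26 | 0.0729 |
| amber run | 49 | 0.1073 |
| green run | 2.0 | 0.0042 |
| green run | 3.7 | 0.0064 |
| green run | 7.1 | 0.0165 |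
| green run | 14 | 0.0312 |
| green run | 26 | 0.0541 |
| green run | 49 | 0.0728 |
| blue run | 2.0 | 0.0053 |
| blue run | 3.7 | 0.0131 |
| blue run | 7.1 | 0.0282 |
| blue run | 14 | 0.0586 |
| blue run | 26 | 0.1033 |
| blue run | 49 | 0.1314 |
| ochre run | 2.0 | 0.0037 |
| ochre run | 3.7 | 0.0109 |
| ochre run | 7.1 | 0.0228 |
| ochre run | 14 | 0.0462 |
| ochre run | 26 | 0.0823 |
| ochre run | 49 | 0.1134 |

(readings scatter by 0.001 M)

- Overall: starting material + partner -> product, with free catalyst as catalyst.
- Constant volume, constant temperature.
- A reading of a species includes what of it is bound.
- "The second partner" is partner.
- An order is taken over about fifteen percent of the charge, up and down.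

- the power of [partner] that the first rate follows, about the charge of the amber run; measure it at two percent of starting material made into product
- the power of [free catalyst] that the first rate follows, about the charge of the amber run; measure it at two percent of starting material made into product
- product in the grey run at 200 min, as a share of the starting material charged

**What do the runs show?** A straight stretch, then a slowing. The amber run makes 0.00292 M/min up to 14 min, yet by 49 min its product is 42.9% of the starting material charged.

**Is the catalyst dying?** I doubt it. With first-order loss of catalyst, a rate proportional to catalyst and the other charges held, final product scales with the catalyst charged. The blue run has 1.46 times the amber catalyst and 0.00419 M/min early, 1.43 times the amber rate, but at 49 min it holds 1.22 times the amber product. So I suppose that partner leaks first-order while product takes it at a steady rate.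

**Integrate that.** On that supposition partner obeys a linear equation and reaches zero. The share of the partner charge that becomes product is the logarithm of one plus ρ, divided by ρ. The amber run's last reading is 39.0% of its partner charge and still creeping, so I take ρ = 4.00, the leak ratio: leak constant times partner charge, over product rate. That share is then 40.2%, and the leak constant is 0.0425 /min.

**Test it elsewhere.** The blue run, with that constant and its own rate, has ρ = 2.79, which gives 47.8% of its partner charge. Its reading at 49 min is 47.8%.

**The weak spot?** I read ρ as if the amber run had stopped. The reckoned stop comes at 37.9 min, earlier than that reading.

**Your answers?** The grey run has the amber charge, so I say 44.3% of its starting material. The catalyst order across blue and amber reads 0.948, and I take the partner order as close to zero, as my steady rate assumes.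

**And the forecast?** It gives 0.15 (−0.1 to 0.45) for partner, 1 (0.8 to 1.2) for catalyst and 52% (46% to 72%) for the grey run, on the ground that “This suggests the catalyst is dying, or possibly inhibition”. My figure lies below its range.

    free catalyst + starting material → catalyst-substrate complex (5.166 /M/min)
    catalyst-substrate complex + partner → loaded catalyst (12.72 /M/min)
    loaded catalyst → product + free catalyst (0.5676 /min)
    2 starting material ⇌ idle substrate dimer, settled at all times (5.660 /M)
    partner → lost reagent (0.04032 /min)

The flask gives 0.077 for partner, 0.86 for free catalyst and 43.7% for the grey run. Free catalyst took up starting material, the catalyst-substrate complex took partner and the loaded catalyst released product, near zero order in partner, while partner went to lost reagent alongside with a lifetime of 24.8 min. By 200 min the grey product equals 39.7% of its partner charge. The green run, with rate 0.0025 M/min where two percent of the amber starting material would have turned, has ρ = 2.96, which reckons 54.3% of its starting material at the stop, and its product comes to half of its starting material at 52.8 min.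

(Readings and results stem from a simulated flask with constants of no real substance; noise was put on by code.)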